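All runs are calculated for an exercise; the scatter is artificial.

In the grey run the complex with one exchanged rose faster up to 8.00 min than in the stretch from there to 40.0 min: it gained 21.8 %, then a further 7.7 percentage points. I had these two runs and wanted the five flasks below.

| flask | starting complex | incoming ligand | remark | time |
|---|---|---|---|---|
| red | 0.75 M | 0.30 equiv | run made earlier |  |
| grey | 1 M | 0.30 equiv | run made earlier |  |
| alder | 0.50 M | 0.300 equiv |  | 2.0 h |
| elm | 0.50 M | 0.600 equiv |  | 2.0 h |
| larch | 0.50 M | 1.20 equiv |  | 2.0 h |
| birch | 0.50 M | 2.50 equiv |  | 2.0 h |
| maple | 0.50 M | 5.00 equiv |  | 2.0 h |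

| run | time / min | complex with one exchanged / % | starting complex / % |
|---|---|---|---|
| red | 8.00 | 20.1 | 77.7 |
| red | 15.0 | 25.4 | 72.8 |
| red | 20.0 | 27.0 | 71.3 |
| red | 30.0 | 28.4 | 69.0 |
| red | 40.0 | 29.2 | 66.9 |
| grey | 3.00 | 12.3 | 84.2 |
| grey | 8.00 | 21.8 | 76.3 |
| grey | 15.0 | 28.1 | 69.9 |
| grey | 25.0 | 28.5 | 68.4 |
| grey | 30.0 | 28.8 | 66.8 |
| grey | 40.0 | 29.5 | 65.7 |

(standard deviation of a reading: 0.5 percentage points)

- "hardly changes" means that all values lie within two and a half points (for a concentration: within two and a half percent of the largest)

- amount of complex with one exchanged at the end, in percent of the starting complex charged for alder, elm, larch, birch, maple, in this order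
- how that number moves from the first to the last of them (falls all the way / falls, then rises / rises all the way / hardly changes / rises, then falls)

At the last grey reading the complex with one exchanged stood 0.500 % of the starting complex charged below the ligand charge, a gap no larger than the scatter of a reading, so I read the incoming ligand as the limiting reagent in the grey run. Read as a second-order exchange, the grey reading at 8.00 min gave me a rate constant of 0.183 M⁻¹ min⁻¹.

From this I carried the exchange half-life, the time in which the forward exchange alone would halve the starting complex with the incoming ligand held at its charge, a pseudo-first-order time. For alder it came to 25.2 min.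

The ladder began at maple, with 1.51 min, which was shorter than the 6.30 min of larch. Alder's half-life came next, still shorter than the 2.0 h allowed. The gap in the grey balance, read as 4.80 % by 40.0 min, grew more slowly than alder's half-life implied for the exchange.

So I committed to the ligand charge itself for alder and elm. For larch and beyond I expected something below the full charge of complex, but the runs gave me no amount.

The forecast said 29 %, 57 %, 81 %, 46 % and 10 %, and that the row rises, then falls. Its ground for the fall was: “With excess ligand, the slow second exchange eats the product”.

The flasks gave 29.7 %, 57.4 %, 84.8 %, 78.3 % and 63.4 %, and the row rises, then falls.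

    starting complex + incoming ligand ⇌ leaving ligand + complex with one exchanged (K = 49.0, k = 0.00432 M⁻¹ s⁻¹)
    complex with one exchanged + incoming ligand ⇌ leaving ligand + complex with two exchanged (K = 0.204, k = 0.0135 M⁻¹ s⁻¹)
    leaving ligand + starting complex → side product (k = 1.16 × 10⁻⁴ M⁻¹ s⁻¹)

The row turned at 1.4 equiv, and the complex with two exchanged stood higher at the end in maple, at 35.4 %, than the 4.88 % in larch. In alder, 25.2 min fitted 4.76 times into 2.0 h, and the incoming ligand ended at 0.75 % of its charge with starting complex at 63.4 %. In maple, 1.51 min fitted 79.5 times, and the starting complex stood at 0.468 % after 2.00 h.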